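**Plan**

1. The target is numbered as a 2H-chromen-5(4aH)-one: O1, C2 (CMe2), C3=C4, C4a (quaternary, R), C5 (C=O), C6 (isobutyryl), C7 (OH), C8 (prenyl), C8a.
2. Retrosynthesis: the pyran is cut at O1–C8a and at C3=C4, which gives 2-methylbut-3-en-2-ol and a 5-methoxy-6-propenyl-cyclohexa-2,4-dienone. The C4a–C4 bond (an allyl group) is cut next, which re-aromatises the ring to the 4-O-methyl ether of deoxycohumulone. The two ring–prenyl bonds and the ring–acyl bond are cut last, back to phloroglucinol.
3. Forward: the benzene ring is acylated, prenylated twice and O-methylated (the methoxy group is the leaving group for the last step). Dearomative C-allylation turns it into the cyclohexadienone ring and creates C4a. The allyl group is isomerised to propenyl, and the pyran ring is annulated last, in one flask.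
4. Enabling feature: C8a is the alkoxy-bearing end of a doubly vinylogous ester (C8a=C8–C7=C6–C5=O) and is bonded to the quaternary C4a, which carries a 1-alkenyl group. An alcohol exchanged in at C8a therefore places the 1,1-dimethylallyl olefin where ring-closing metathesis with the C4a alkenyl carbon gives the six-membered ring O1–C2–C3–C4–C4a–C8a.
5. Stereochemistry: C4a is the only stereocenter. It is set by catalyst control in the asymmetric allylic alkylation, where the chiral diphosphine on palladium distinguishes the two enantiotopic faces at each prenylated ring carbon of the symmetric phenol. Being quaternary, it is carried unchanged to the end.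

Key step: step 6

Remark on the chemistry: the sense of induction of the chiral palladium catalyst on this nucleophile cannot be predicted with confidence. The route is written for whichever ligand enantiomer is found to give (S)-8.

**Step 1**
Reactants: 1 phloroglucinol (benzene-1,3,5-triol); 2 2-methylpropanoyl chloride (isobutyryl chloride)
Product: 3 2-methyl-1-(2,4,6-trihydroxyphenyl)propan-1-one (phlorisobutyrophenone)
Conditions: AlCl3 (3 equiv), PhNO2, 0 → 65 °C; aq. HCl work-up
Reagents that add atoms: none
Why: Friedel–Crafts C-acylation of the very electron-rich triol should stop after one acyl group, because the aryl ketone formed is deactivated and held as its aluminium chelate.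

**Step 2**
Reactants: 3 phlorisobutyrophenone; 4 1-bromo-3-methylbut-2-ene (prenyl bromide)
Product: 5 2-methyl-1-[2,4,6-trihydroxy-3,5-bis(3-methylbut-2-en-1-yl)phenyl]propan-1-one (deoxycohumulone)
Conditions: 4 (2.1 equiv), 10% aq. KOH, 0 °C
Reagents that add atoms: none
Why: Phenolate C-alkylation (C-prenylation) in water, where hydrogen bonding to the phenoxide oxygens suppresses O-alkylation, should place one prenyl group on each of the two free ring carbons, which are ortho and para to phenoxide oxygens.

**Step 3**
Reactants: 5 deoxycohumulone
Product: 6 1-[2,6-dihydroxy-4-methoxy-3,5-bis(3-methylbut-2-en-1-yl)phenyl]-2-methylpropan-1-one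
Conditions: Me2SO4 (1.05 equiv), K2CO3 (1.1 equiv), acetone, rt
Reagents that add atoms: dimethyl sulfate, COS(=O)(=O)OC
Why: Williamson O-methylation under weak base should select the 4-OH, which is para to the acyl group and the most acidic, while the two ortho hydroxyls are held in hydrogen bonds to the ketone.

**Step 4**
Reactants: 6 4-O-methyl-deoxycohumulone; 7 methyl prop-2-en-1-yl carbonate (allyl methyl carbonate)
Product: 8 (6S)-3-hydroxy-5-methoxy-4,6-bis(3-methylbut-2-en-1-yl)-2-(2-methylpropanoyl)-6-(prop-2-en-1-yl)cyclohexa-2,4-dien-1-one
Conditions: 7 (1.1 equiv), Pd2(dba)3·CHCl3 (2.5 mol %), trans-N,N'-bis[2-(diphenylphosphanyl)benzoyl]cyclohexane-1,2-diamine (7.5 mol %; the enantiomer that delivers the (6S)-dienone), CH2Cl2, 0 °C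
Reagents that add atoms: none
Why: Dearomative Tsuji–Trost asymmetric allylic alkylation, in which the phenolate formed by the methoxide released from 7 attacks the π-allylpalladium complex through a prenylated ring carbon (ortho to one phenoxide oxygen, para to the other), should give the cyclohexadienone; the new quaternary stereocenter is set by the chiral pocket of the diphosphine, which distinguishes the two enantiotopic faces at each prenylated carbon.

**Step 5**
Reactants: 8 the (6S)-allyl dienone
Product: 9 (6R)-3-hydroxy-5-methoxy-4,6-bis(3-methylbut-2-en-1-yl)-2-(2-methylpropanoyl)-6-[(1E)-prop-1-en-1-yl]cyclohexa-2,4-dien-1-one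
Conditions: [Ir(cod)(PMePh2)2]PF6 (3 mol %; activated with H2, then degassed), THF, rt
Reagents that add atoms: none
Why: Iridium-hydride olefin isomerisation (insertion, then β-hydride elimination) should move only the monosubstituted terminal double bond by one position, because the trisubstituted prenyl olefins do not insert and the quaternary C4a stops further migration; the stereocenter is untouched and its descriptor changes from S to R only because the ranking of the substituents changes.

**Step 6**
Reactants: 9 the (6R)-propenyl dienone; 10 2-methylbut-3-en-2-ol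
Product: 12 (4aR)-7-hydroxy-2,2-dimethyl-4a,8-bis(3-methylbut-2-en-1-yl)-6-(2-methylpropanoyl)-2H-chromen-5(4aH)-one, via 1,1-dimethylallyl enol ether 11 (not isolated)
Conditions: 10 (10 equiv), PPTS (0.3 equiv), 5 Å MS, PhMe, 60 °C; then second-generation Hoveyda–Grubbs catalyst RuCl2(H2IMes)(=CH-C6H4-2-OiPr) (10 mol %), 60 °C, Ar sweep
Reagents that add atoms: none
Why: Proposed new method: the pyridinium acid protonates the C5/acyl carbonyl system of 9, which makes C8a an oxocarbenium-type carbon, so that 10 adds and methanol leaves (taken up by the sieves) to give 11, whose terminal vinyl group is then taken up by the ruthenium alkylidene and closed onto the C4a propenyl carbon with loss of propene, an irreversible step that drains the unfavourable exchange equilibrium. The closest known reaction types are the acid-catalysed alcohol exchange of 3-alkoxy-enones (vinylogous transesterification), the Saucy–Marbet-type exchange of tertiary allylic alcohols onto enol ethers, and ring-closing metathesis of 1,1-dimethylallyl aryl or enol ethers with a neighbouring alkenyl group to 2,2-dimethyl-2H-pyrans; what is new is their coupling in one flask at a hindered vinylogous ester with a tertiary allylic alcohol. The pyran ring (O1, C2, C3, C4, C4a, C8a) closes by ring-closing olefin metathesis as a six-membered ring, which forces the cis geometry of C3=C4. No stereocenter is formed; C4a is quaternary, cannot epimerise and is carried through unchanged. The step needs site selectivity at C8a, secured because only C8a carries an alkoxy leaving group while the C7 hydroxyl is locked in its chelate to the acyl group, and chemoselectivity among the three olefins on the ring, secured because only the propenyl group gives a six-membered ring whereas either prenyl group would give a seven-membered ring through a trisubstituted olefin; adding the catalyst only after the exchange has started limits metathesis of 9 itself.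

**Compound list**

1 | phloroglucinol (benzene-1,3,5-triol) | Oc1cc(O)cc(O)c1 | starting material
2 | 2-methylpropanoyl chloride | CC(C)C(=O)Cl | starting material
3 | 2-methyl-1-(2,4,6-trihydroxyphenyl)propan-1-one | CC(C)C(=O)c1c(O)cc(O)cc1O | intermediate
4 | 1-bromo-3-methylbut-2-ene | CC(C)=CCBr | starting material
5 | 2-methyl-1-[2,4,6-trihydroxy-3,5-bis(3-methylbut-2-en-1-yl)phenyl]propan-1-one | CC(C)=CCc1c(O)c(CC=C(C)C)c(O)c(C(=O)C(C)C)c1O | intermediate
6 | 1-[2,6-dihydroxy-4-methoxy-3,5-bis(3-methylbut-2-en-1-yl)phenyl]-2-methylpropan-1-one | COc1c(CC=C(C)C)c(O)c(C(=O)C(C)C)c(O)c1CC=C(C)C | intermediate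
7 | methyl prop-2-en-1-yl carbonate | C=CCOC(=O)OC | starting material
8 | (6S)-3-hydroxy-5-methoxy-4,6-bis(3-methylbut-2-en-1-yl)-2-(2-methylpropanoyl)-6-(prop-2-en-1-yl)cyclohexa-2,4-dien-1-one | CC(C)=CCC1=C(OC)[C@](CC=C)(CC=C(C)C)C(=O)C(C(=O)C(C)C)=C1O | intermediate
9 | (6R)-3-hydroxy-5-methoxy-4,6-bis(3-methylbut-2-en-1-yl)-2-(2-methylpropanoyl)-6-[(1E)-prop-1-en-1-yl]cyclohexa-2,4-dien-1-one | CC(C)=CCC1=C(OC)[C@](/C=C/C)(CC=C(C)C)C(=O)C(C(=O)C(C)C)=C1O | intermediate
10 | 2-methylbut-3-en-2-ol | CC(C)(O)C=C | starting material
11 | (6R)-3-hydroxy-4,6-bis(3-methylbut-2-en-1-yl)-5-[(2-methylbut-3-en-2-yl)oxy]-2-(2-methylpropanoyl)-6-[(1E)-prop-1-en-1-yl]cyclohexa-2,4-dien-1-one | CC(C)=CCC1=C(OC(C)(C)C=C)[C@](/C=C/C)(CC=C(C)C)C(=O)C(C(=O)C(C)C)=C1O | intermediate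
12 | (4aR)-7-hydroxy-2,2-dimethyl-4a,8-bis(3-methylbut-2-en-1-yl)-6-(2-methylpropanoyl)-2H-chromen-5(4aH)-one | CC(C)=CCC1=C2OC(C)(C)C=C[C@@]2(CC=C(C)C)C(=O)C(C(=O)C(C)C)=C1O | target

**Step count and risks**

Total step count: 6. Longest linear sequence: 6 steps, from phloroglucinol.

Steps most likely to fail:

Step 6 (proposed new method). The alkoxy exchange at the crowded C8a may not reach a useful level before the ruthenium catalyst decays. The tertiary allylic alcohol may ionise under the acid and transfer a dimethylallyl cation to the enol. Metathesis may also close onto a prenyl group of 9 before the ether has formed. The fallback uses known chemistry and makes the ether oxygen–carbon bond on the aromatic ring, so that only the olefin is formed in the last step. It sets out from 5. Copper-catalysed O-propargylation of the 4-OH (3-chloro-3-methylbut-1-yne, K2CO3, KI cat., CuI cat., acetone, 50 °C) should give the aryl 1,1-dimethylpropargyl ether F1. Asymmetric allylic dearomatisation under the conditions of step 4 should give the propargyloxy dienone F2. Semihydrogenation of the alkyne (H2, Pd/CaCO3 poisoned with Pb(OAc)2, quinoline, EtOAc) should give the 1,1-dimethylallyloxy dienone F3. Isomerisation of the allyl group as in step 5 returns to the route at 11, now isolated, which is closed to 12 with the second-generation Hoveyda–Grubbs catalyst in PhMe at 60 °C.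

Step 4. Discrimination between the two enantiotopic faces at each prenylated ring carbon may be poor, and allylation may go to a phenol oxygen or proceed a second time on the product. The fallback replaces asymmetric catalysis by resolution. It sets out from 6. Allylation with 7 and the achiral zerovalent palladium catalyst Pd(PPh3)4 in THF should give the racemic allyl dienone F4, which is separated by preparative HPLC on a chiral stationary phase (amylose tris(3,5-dimethylphenylcarbamate)). It comes back to the route at 8.

Step 3. With the 4-OH crowded by two prenyl groups, methylation may drift to an ortho hydroxyl or to a ring carbon, or go twice. The fallback changes the order so that the methyl ether is made before the ring is crowded. It sets out from 3. O-Methylation (Me2SO4, K2CO3, acetone) of the unhindered para hydroxyl should give 1-(2,6-dihydroxy-4-methoxyphenyl)-2-methylpropan-1-one F5, and bis-C-prenylation with 4 under the conditions of step 2 comes back to the route at 6.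

**Further compounds**

F1 | step 6 | 1-{2,6-dihydroxy-4-[(2-methylbut-3-yn-2-yl)oxy]-3,5-bis(3-methylbut-2-en-1-yl)phenyl}-2-methylpropan-1-one | C#CC(C)(C)Oc1c(CC=C(C)C)c(O)c(C(=O)C(C)C)c(O)c1CC=C(C)C
F2 | step 6 | (6S)-3-hydroxy-4,6-bis(3-methylbut-2-en-1-yl)-5-[(2-methylbut-3-yn-2-yl)oxy]-2-(2-methylpropanoyl)-6-(prop-2-en-1-yl)cyclohexa-2,4-dien-1-one | CC(C)=CCC1=C(OC(C)(C)C#C)[C@](CC=C)(CC=C(C)C)C(=O)C(C(=O)C(C)C)=C1O
F3 | step 6 | (6S)-3-hydroxy-4,6-bis(3-methylbut-2-en-1-yl)-5-[(2-methylbut-3-en-2-yl)oxy]-2-(2-methylpropanoyl)-6-(prop-2-en-1-yl)cyclohexa-2,4-dien-1-one | CC(C)=CCC1=C(OC(C)(C)C=C)[C@](CC=C)(CC=C(C)C)C(=O)C(C(=O)C(C)C)=C1O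
F4 | step 4 | racemic 3-hydroxy-5-methoxy-4,6-bis(3-methylbut-2-en-1-yl)-2-(2-methylpropanoyl)-6-(prop-2-en-1-yl)cyclohexa-2,4-dien-1-one | CC(C)=CCC1=C(OC)C(CC=C)(CC=C(C)C)C(=O)C(C(=O)C(C)C)=C1O
F5 | step 3 | 1-(2,6-dihydroxy-4-methoxyphenyl)-2-methylpropan-1-one | COc1cc(O)c(C(=O)C(C)C)c(O)c1
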